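**Retrosynthetic overview**
- Cyclohexane halogens last: ring alkene → epoxide anti to the oxanyl group → trans-diaxial bromohydrin → bromonium/chloride → thermal diaxial-to-diequatorial halogen interchange.
- Oxane ring second: 6-endo bromoetherification of the tertiary alcohol onto the prenyl alkene, which also sets C5–Br.
- Oxane C2 (tertiary carbinol): Felkin–Anh methyl addition to an α-carbamoyloxy ketone.
- Key C–C bond (future oxane C2–C3): an enantioenriched α-oxygenated organolithium (polarity-reversed carbinol carbon, from a homoprenyl carbamate with s-BuLi/(+)-sparteine) is acylated by a cyclohexenyl Weinreb amide, so two oxygen-bearing, normally electrophilic carbons are joined.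
- Cyclohexene ring first: auxiliary-controlled Diels–Alder of isoprene with a chiral acrylimide.

Assumption: acrylimide 2, (+)-sparteine and the L-configured Shi ketone are bought as catalogue compounds. Cyclohexane locants are primed, with C1′ the carbon bonded to the oxane.

**Step 1**
Reactants: 1 isoprene; 2 (4S)-4-benzyl-3-(prop-2-enoyl)-1,3-oxazolidin-2-one
Product: 3 (4S)-4-benzyl-3-[(1R)-4-methylcyclohex-3-ene-1-carbonyl]-1,3-oxazolidin-2-one
Conditions: Et2AlCl (1.4 equiv), CH2Cl2, −100 → −78 °C; recrystallise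
Reagents that add atoms: none
Why: Auxiliary-controlled Diels–Alder reaction in which isoprene adds to the Et2AlCl-chelated s-cis acrylimide on the face away from the benzyl group with para regiochemistry, setting the ring stereocentre as R.

**Step 2**
Reactants: 3 (4S)-4-benzyl-3-[(1R)-4-methylcyclohex-3-ene-1-carbonyl]-1,3-oxazolidin-2-one
Product: 4 (1R)-N-methoxy-N,4-dimethylcyclohex-3-ene-1-carboxamide
Conditions: MeNH(OMe)·HCl, AlMe3, CH2Cl2, −15 → 0 °C
Reagents that add atoms: N,O-dimethylhydroxylamine hydrochloride, CNOC.Cl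
Why: Weinreb transamidation by the aluminium amide attacks the exocyclic carbonyl under non-basic conditions, so the α-stereocentre is untouched and the auxiliary is returned.

**Step 3**
Reactants: 5 4-methylpent-3-en-1-ol
Product: 6 4-methylpent-3-en-1-yl N,N-di(propan-2-yl)carbamate
Conditions: NaH, THF, 0 °C; then i-Pr2NCOCl, reflux
Reagents that add atoms: N,N-di(propan-2-yl)carbamoyl chloride, CC(C)N(C(C)C)C(Cl)=O
Why: O-Carbamoylation of the sodium alkoxide gives the Hoppe-type carbamate whose carbonyl group directs and stabilises the later α-lithiation.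

**Step 4**
Reactants: 6 4-methylpent-3-en-1-yl N,N-di(propan-2-yl)carbamate (1.5 equiv); 4 (1R)-N-methoxy-N,4-dimethylcyclohex-3-ene-1-carboxamide
Product: 9 (2S)-5-methyl-1-[(1R)-4-methylcyclohex-3-en-1-yl]-1-oxohex-4-en-2-yl N,N-di(propan-2-yl)carbamate, via (R)-lithiated carbamate 7 (not isolated), via lithium carbinolamine chelate 8 (not isolated)
Conditions: s-BuLi, (+)-sparteine, Et2O, −78 °C, 5 h; then 4, −78 °C, 4 h; AcOH/Et2O quench at −78 °C
Reagents that add atoms: none
Why: Hoppe asymmetric deprotonation–acylation, in which s-BuLi/(+)-sparteine removes the pro-R hydrogen next to oxygen to give the configurationally stable α-oxy organolithium 7 (a nucleophile at a carbon that is normally electrophilic), which is acylated with retention by the Weinreb amide to set the future oxane C3 as S, while chelate 8 keeps the epimerisable ketone masked until the cold quench.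

**Step 5**
Reactants: 9 (2S)-5-methyl-1-[(1R)-4-methylcyclohex-3-en-1-yl]-1-oxohex-4-en-2-yl N,N-di(propan-2-yl)carbamate
Product: 11 (2S,3S)-6-methyl-2-[(1R)-4-methylcyclohex-3-en-1-yl]hept-5-ene-2,3-diol, via dichlorocerium alkoxide 10 (not isolated)
Conditions: MeLi, CeCl3 (MeCeCl2), THF, −78 °C; then LiAlH4, −78 °C → reflux
Reagents that add atoms: methyllithium, [Li]C
Why: Polar Felkin–Anh 1,2-addition of the weakly basic, poorly chelating MeCeCl2 anti to the bulky carbamoyloxy group (passing the α-hydrogen) sets the tertiary carbinol as S (syn-diol), and LiAlH4 then cleaves the carbamate reductively in the same pot.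

**Step 6**
Reactants: 11 (2S,3S)-6-methyl-2-[(1R)-4-methylcyclohex-3-en-1-yl]hept-5-ene-2,3-diol
Product: 12 (2S,3S)-2-hydroxy-6-methyl-2-[(1R)-4-methylcyclohex-3-en-1-yl]hept-5-en-3-yl acetate
Conditions: Ac2O, pyridine, 4-(dimethylamino)pyridine (cat.), CH2Cl2, 0 °C → rt
Reagents that add atoms: acetic anhydride, CC(=O)OC(C)=O
Why: Chemoselective acylation of the secondary hydroxyl (the tertiary one is too hindered), which also blocks this oxygen from competing in the next cyclisation.

**Step 7**
Reactants: 12 (2S,3S)-2-hydroxy-6-methyl-2-[(1R)-4-methylcyclohex-3-en-1-yl]hept-5-en-3-yl acetate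
Product: 13 (2S,3S,5S)-5-bromo-2,6,6-trimethyl-2-[(1R)-4-methylcyclohex-3-en-1-yl]oxan-3-yl acetate
Conditions: 2,4,4,6-tetrabromocyclohexa-2,5-dien-1-one (TBCO, 1.05 equiv), MeNO2, 0 °C, dark
Reagents that add atoms: 2,4,4,6-tetrabromocyclohexa-2,5-dien-1-one, O=C1C(Br)=CC(Br)(Br)C=C1Br
Why: 6-endo Markovnikov bromoetherification, in which the reversibly formed bromonium ion of the prenyl alkene is captured by the tertiary hydroxyl through a chair with cyclohexenyl equatorial and the C2-methyl and acetoxy groups axial, anti addition placing bromine equatorial (5S), whereas the ring alkene could only be captured through a boat-like bridged transition state.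

**Step 8**
Reactants: 13 (2S,3S,5S)-5-bromo-2,6,6-trimethyl-2-[(1R)-4-methylcyclohex-3-en-1-yl]oxan-3-yl acetate
Product: 14 (2S,3S,5S)-5-bromo-2,6,6-trimethyl-2-[(1S,3R,6R)-6-methyl-7-oxabicyclo[4.1.0]heptan-3-yl]oxan-3-yl acetate
Conditions: 1,2:4,5-di-O-isopropylidene-β-L-erythro-2,3-hexodiulo-2,6-pyranose (L-configured Shi ketone, 30 mol %), KHSO5 (as 2KHSO5·KHSO4·K2SO4), K2CO3, Bu4NHSO4 (cat.), MeCN/dimethoxymethane/aq. buffer pH 10.5, 0 °C
Reagents that add atoms: potassium peroxymonosulfate KHSO5, [K+].[O-]S(=O)(=O)OO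
Why: Shi asymmetric epoxidation, in which the chiral dioxirane delivers oxygen through the spiro transition state to the alkene face anti to the oxanyl group (reagent control, the C1′ centre being remote), giving the epoxide whose diaxial opening falls on the tertiary carbon.

**Step 9**
Reactants: 14 (2S,3S,5S)-5-bromo-2,6,6-trimethyl-2-[(1S,3R,6R)-6-methyl-7-oxabicyclo[4.1.0]heptan-3-yl]oxan-3-yl acetate
Product: 15 (2S,3S,5S)-5-bromo-2-[(1R,3S,4S)-4-bromo-3-hydroxy-4-methylcyclohexyl]-2,6,6-trimethyloxan-3-yl acetate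
Conditions: 48% aq. HBr (1.5 equiv), CHCl3, −20 °C, 15 min; cold NaHCO3 wash; used at once
Reagents that add atoms: hydrogen bromide, Br
Why: Acid-mediated trans-diaxial (Fürst–Plattner) epoxide opening, for which the diaxial path and the Markovnikov preference coincide in this diastereomer, so bromide enters with inversion at the tertiary carbon and leaves an axial secondary alcohol anti-periplanar to C–Br.

**Step 10**
Reactants: 15 (2S,3S,5S)-5-bromo-2-[(1R,3S,4S)-4-bromo-3-hydroxy-4-methylcyclohexyl]-2,6,6-trimethyloxan-3-yl acetate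
Product: 18 acetylcaespitol, via bromonium chloride 16 (not isolated), via diaxial bromochloride 17 (not isolated)
Conditions: 1-chloro-N,N,2-trimethylprop-1-en-1-amine (1.5 equiv), CH2Cl2, 0 °C → rt; then evaporate, PhCl, 120 °C
Reagents that add atoms: 1-chloro-N,N,2-trimethylprop-1-en-1-amine, CC(C)=C(Cl)N(C)C
Why: Deoxychlorination with neighbouring-group participation followed by thermal 1,2-dihalide interchange, in which the activated axial hydroxyl is displaced by the anti-periplanar bromine to give bromonium ion 16 on the face syn to the oxanyl group, chloride opens it from the other face (diaxially at the secondary carbon to 17, or at the tertiary carbon to 18 directly), and heating converts 17 into the trans-diequatorial tertiary chloride/secondary bromide by the suprafacial halogen exchange known for trans-diaxial vicinal dihalides, so both opening modes converge on the target.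

**Compound list**
1 | isoprene (2-methylbuta-1,3-diene) | C=CC(C)=C | starting material
2 | (4S)-4-benzyl-3-(prop-2-enoyl)-1,3-oxazolidin-2-one | C=CC(=O)N1[C@@H](Cc2ccccc2)COC1=O | starting material
3 | (4S)-4-benzyl-3-[(1R)-4-methylcyclohex-3-ene-1-carbonyl]-1,3-oxazolidin-2-one | O=C([C@@H]1CCC(C)=CC1)N1[C@@H](Cc2ccccc2)COC1=O | intermediate
4 | (1R)-N-methoxy-N,4-dimethylcyclohex-3-ene-1-carboxamide | CON(C)C(=O)[C@@H]1CCC(C)=CC1 | intermediate
5 | 4-methylpent-3-en-1-ol | CC(C)=CCCO | starting material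
6 | 4-methylpent-3-en-1-yl N,N-di(propan-2-yl)carbamate | CC(C)=CCCOC(=O)N(C(C)C)C(C)C | intermediate
7 | (1R)-1-lithio-4-methylpent-3-en-1-yl N,N-di(propan-2-yl)carbamate as its (+)-sparteine complex (ligand not drawn) | CC(C)=CC[C@@H]([Li])OC(=O)N(C(C)C)C(C)C | intermediate
8 | lithium alkoxide of the tetrahedral adduct of 7 to 4 (N-methoxy-N-methyl carbinolamine, either configuration at the transient carbinolamine carbon) | CC(C)=CC[C@H](OC(=O)N(C(C)C)C(C)C)C(O[Li])(N(C)OC)[C@@H]1CCC(C)=CC1 | intermediate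
9 | (2S)-5-methyl-1-[(1R)-4-methylcyclohex-3-en-1-yl]-1-oxohex-4-en-2-yl N,N-di(propan-2-yl)carbamate | CC(C)=CC[C@H](OC(=O)N(C(C)C)C(C)C)C(=O)[C@@H]1CCC(C)=CC1 | intermediate
10 | dichlorocerium alkoxide of (2S,3S)-2-hydroxy-6-methyl-2-[(1R)-4-methylcyclohex-3-en-1-yl]hept-5-en-3-yl N,N-di(propan-2-yl)carbamate | CC(C)=CC[C@H](OC(=O)N(C(C)C)C(C)C)[C@@](C)(O[Ce](Cl)Cl)[C@@H]1CCC(C)=CC1 | intermediate
11 | (2S,3S)-6-methyl-2-[(1R)-4-methylcyclohex-3-en-1-yl]hept-5-ene-2,3-diol | CC(C)=CC[C@H](O)[C@@](C)(O)[C@@H]1CCC(C)=CC1 | intermediate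
12 | (2S,3S)-2-hydroxy-6-methyl-2-[(1R)-4-methylcyclohex-3-en-1-yl]hept-5-en-3-yl acetate | CC(C)=CC[C@H](OC(C)=O)[C@@](C)(O)[C@@H]1CCC(C)=CC1 | intermediate
13 | (2S,3S,5S)-5-bromo-2,6,6-trimethyl-2-[(1R)-4-methylcyclohex-3-en-1-yl]oxan-3-yl acetate | CC(=O)O[C@H]1C[C@H](Br)C(C)(C)O[C@@]1(C)[C@@H]1CCC(C)=CC1 | intermediate
14 | (2S,3S,5S)-5-bromo-2,6,6-trimethyl-2-[(1S,3R,6R)-6-methyl-7-oxabicyclo[4.1.0]heptan-3-yl]oxan-3-yl acetate (epoxide oxygen anti to the oxanyl group) | CC(=O)O[C@H]1C[C@H](Br)C(C)(C)O[C@@]1(C)[C@@H]1CC[C@@]2(C)O[C@H]2C1 | intermediate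
15 | (2S,3S,5S)-5-bromo-2-[(1R,3S,4S)-4-bromo-3-hydroxy-4-methylcyclohexyl]-2,6,6-trimethyloxan-3-yl acetate (tertiary Br and secondary OH trans-diaxial) | CC(=O)O[C@H]1C[C@H](Br)C(C)(C)O[C@@]1(C)[C@@H]1CC[C@](C)(Br)[C@@H](O)C1 | intermediate
16 | bridged bromonium chloride of the cyclohexane C3′–C4′ bond, bromine on the face syn to the oxanyl group | CC(=O)O[C@H]1C[C@H](Br)C(C)(C)O[C@@]1(C)[C@@H]1CC[C@]2(C)[Br+][C@@H]2C1.[Cl-] | intermediate
17 | (2S,3S,5S)-5-bromo-2-[(1R,3S,4S)-4-bromo-3-chloro-4-methylcyclohexyl]-2,6,6-trimethyloxan-3-yl acetate (halogens trans-diaxial) | CC(=O)O[C@H]1C[C@H](Br)C(C)(C)O[C@@]1(C)[C@@H]1CC[C@](C)(Br)[C@@H](Cl)C1 | intermediate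
18 | acetylcaespitol, (2S,3S,5S)-5-bromo-2-[(1R,3R,4R)-3-bromo-4-chloro-4-methylcyclohexyl]-2,6,6-trimethyloxan-3-yl acetate | CC(=O)O[C@H]1C[C@H](Br)C(C)(C)O[C@@]1(C)[C@@H]1CC[C@@](C)(Cl)[C@H](Br)C1 | target

**Step count and risks**
Total steps: 10. Longest linear sequence: 9 steps (1, 2, 4–10); step 3 is a one-step side branch.

Step 4 is the most exposed. The bulky sparteine-bound organolithium may add slowly to the α-branched Weinreb amide or deprotonate it instead. Fallback: starting from 4, reduce with i-Bu2AlH (THF, −78 °C) to (1R)-4-methylcyclohex-3-ene-1-carbaldehyde F1. Add the same lithiated carbamate 7 to this much more electrophilic partner to give the hydroxy carbamate F2 (both carbinol epimers, quenched cold to stop carbamoyl migration). Oxidise with Dess–Martin periodinane (NaHCO3-buffered), which comes back to the route at 9.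

Step 5 depends on non-chelation (Felkin–Anh) control; chelation through the carbamate carbonyl would give the anti-diol. Fallback: starting from 9, methylenate with Cp2TiMe2 (PhMe, 65 °C) to the 1,1-disubstituted alkene F3, then remove the carbamate with LiAlH4 to give the allylic alcohol F4. Hydroxyl-directed epoxidation with VO(acac)2/t-BuOOH (erythro-selective through allylic 1,2-strain) gives the epoxy alcohol F5. LiAlH4 opens its terminal CH2–O bond so that the epoxide carbon becomes the methyl-bearing carbinol, which comes back to the route at 11.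

Step 7 needs Br+ to discriminate between two trisubstituted alkenes and between 6-endo and 5-exo closure. Fallback: starting from 12, use N-bromosuccinimide (2.2 equiv) in aqueous acetone so that both alkenes are consumed in one operation. The side chain is captured by the internal hydroxyl and the ring alkene by water (reversible bromonium formation, diaxial Markovnikov opening), giving the bromo-oxane trans-diaxial bromohydrin F6. K2CO3 in acetone closes it to the epoxide F7 (oxygen syn to the oxanyl group), and LiCl/AcOH in THF opens this diaxially at the secondary carbon to the chlorohydrin F8. Me3SiBr (CH2Cl2, −40 °C) then exchanges the tertiary hydroxyl for bromide with retention (axial attack anti to chlorine). This comes back to the route at 17, which is heated as in step 10.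

**Further compounds**
F1 | step 4 | (1R)-4-methylcyclohex-3-ene-1-carbaldehyde | O=C[C@@H]1CCC(C)=CC1
F2 | step 4 | (2S)-1-hydroxy-5-methyl-1-[(1R)-4-methylcyclohex-3-en-1-yl]hex-4-en-2-yl N,N-di(propan-2-yl)carbamate (both C1 carbinol epimers) | CC(C)=CC[C@H](OC(=O)N(C(C)C)C(C)C)C(O)[C@@H]1CCC(C)=CC1
F3 | step 5 | (3S)-6-methyl-2-[(1R)-4-methylcyclohex-3-en-1-yl]hepta-1,5-dien-3-yl N,N-di(propan-2-yl)carbamate | CC(C)=CC[C@H](OC(=O)N(C(C)C)C(C)C)C(=C)[C@@H]1CCC(C)=CC1
F4 | step 5 | (3S)-6-methyl-2-[(1R)-4-methylcyclohex-3-en-1-yl]hepta-1,5-dien-3-ol | CC(C)=CC[C@H](O)C(=C)[C@@H]1CCC(C)=CC1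
F5 | step 5 | (1S)-4-methyl-1-{(2R)-2-[(1R)-4-methylcyclohex-3-en-1-yl]oxiran-2-yl}pent-3-en-1-ol | CC(C)=CC[C@H](O)[C@]1(CO1)[C@@H]1CCC(C)=CC1
F6 | step 7 | (2S,3S,5S)-5-bromo-2-[(1R,3S,4S)-3-bromo-4-hydroxy-4-methylcyclohexyl]-2,6,6-trimethyloxan-3-yl acetate | CC(=O)O[C@H]1C[C@H](Br)C(C)(C)O[C@@]1(C)[C@@H]1CC[C@](C)(O)[C@@H](Br)C1
F7 | step 7 | (2S,3S,5S)-5-bromo-2,6,6-trimethyl-2-[(1R,3R,6S)-6-methyl-7-oxabicyclo[4.1.0]heptan-3-yl]oxan-3-yl acetate | CC(=O)O[C@H]1C[C@H](Br)C(C)(C)O[C@@]1(C)[C@@H]1CC[C@]2(C)O[C@@H]2C1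
F8 | step 7 | (2S,3S,5S)-5-bromo-2-[(1R,3S,4S)-3-chloro-4-hydroxy-4-methylcyclohexyl]-2,6,6-trimethyloxan-3-yl acetate | CC(=O)O[C@H]1C[C@H](Br)C(C)(C)O[C@@]1(C)[C@@H]1CC[C@](C)(O)[C@@H](Cl)C1
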